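**Retrosynthetic overview**
1. Prinsepiol 11 ⇒ tetraol 10. Both tetrahydrofuran rings close in the last step, one after the other, by 5-exo attack of each C9 hydroxyl on the C7 p-quinone methide (p-hydroxybenzyl cation) of the other half; C7 and C7' are set here.
2. 10 ⇒ bis-dioxolanone 9 by reductive removal of two pivalaldehyde acetal auxiliaries.
3. 9 ⇒ two molecules of monomer 7 by oxidative phenoxyl-radical 8–8' coupling of a C6–C3 unit that already carries the C8 oxygen. The acetal carbon of each dioxolanone directs both new carbinol centres (C8, C8'), and bis-quinone methide 8 is caught by methanol.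
4. 7 ⇒ methylidene dioxolanone 5 + 4-iodo-2-methoxyphenol 6 (Heck); 5 ⇒ (R)-lactic acid 1 + pivalaldehyde 2.
5. Ring order: auxiliary dioxolanone ring first (step 1, destroyed in step 5), then the first and the second tetrahydrofuran ring in the same final operation.

Assumption: lignan numbering is used (C7 benzylic, C8 carbinol, C9 oxymethylene); the benzylic epimer mixtures of 9 and 10 are carried on unseparated because these centres are reset in step 6.

**Route**

Step 1
Reactants: 1 (R)-lactic acid; 2 pivalaldehyde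
Product: 3 (2R,5R)-2-tert-butyl-5-methyl-1,3-dioxolan-4-one
Conditions: TsOH·H2O (cat.), H2SO4 (cat.), pentane, reflux, Dean–Stark; recrystallise from Et2O/pentane, −78 °C
Reagents that add atoms: none
Why: Acid-catalysed acetalisation (Seebach self-regeneration-of-stereocentres acetal) in which the cis isomer, tert-butyl and methyl on the same face, is strongly favoured and is purified by low-temperature crystallisation, so the acetal carbon is set by the lactic acid centre.

Step 2
Reactants: 3 (2R,5R)-2-tert-butyl-5-methyl-1,3-dioxolan-4-one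
Product: 5 (R)-2-tert-butyl-5-methylidene-1,3-dioxolan-4-one, via tertiary bromide 4 (not isolated)
Conditions: NBS (1.05 equiv), AIBN (cat.), CCl4, reflux; filter; then Et3N, 0 °C → rt
Reagents that add atoms: none
Why: Wohl–Ziegler radical bromination at the captodative C5–H followed by E2 loss of HBr toward the methyl group; the lactic acid centre is destroyed on purpose while the acetal carbon, now the only stereocentre, keeps its configuration.

Step 3
Reactants: 5 (R)-2-tert-butyl-5-methylidene-1,3-dioxolan-4-one; 6 4-iodo-2-methoxyphenol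
Product: 7 (2R,5Z)-2-tert-butyl-5-[(4-hydroxy-3-methoxyphenyl)methylidene]-1,3-dioxolan-4-one
Conditions: Pd(OAc)2 (5 mol %), Bu4NCl, NaHCO3, DMF, 60 °C
Reagents that add atoms: none
Why: Mizoroki–Heck arylation under ligand-free Jeffery conditions, in which the aryl group adds to the unsubstituted alkene terminus and syn β-hydride elimination can only use the benzylic hydrogen; the weak base NaHCO3 spares the acylal and the free phenol, and no stereocentre is formed.

Step 4
Reactants: 7 (2R,5Z)-2-tert-butyl-5-[(4-hydroxy-3-methoxyphenyl)methylidene]-1,3-dioxolan-4-one (two molecules)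
Product: 9 (2R,2'R,5S,5'S)-2,2'-di-tert-butyl-5,5'-bis[(4-hydroxy-3-methoxyphenyl)(methoxy)methyl]-5,5'-bi(1,3-dioxolane)-4,4'-dione, via bis-quinone methide 8 (not isolated)
Conditions: Ag2O (0.6–0.8 equiv per 7), CH2Cl2/MeOH 4:1, 0 °C → rt, dark
Reagents that add atoms: methanol (CO)
Why: Proposed new method: Ag2O oxidises the phenol to a phenoxyl radical with high spin density at the captodative C8 (ring-oxygen donor, lactone-carbonyl acceptor), two radicals combine C8–C8' each on the face away from its tert-butyl group (the trans rule known for enolates and 5-yl radicals of 2-tert-butyl-1,3-dioxolan-4-ones) so both tetrasubstituted carbinol carbons are set together as S,S, and methanol adds 1,6 to each quinone methide of 8, rearomatising and making the otherwise reversible coupling irreversible; the closest known reaction type is the Ag2O- or FeCl3-mediated β–β dehydrodimerisation of coniferyl alcohol, sinapyl alcohol and ferulates through bis-quinone methides.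

Step 5
Reactants: 9 (2R,2'R,5S,5'S)-2,2'-di-tert-butyl-5,5'-bis[(4-hydroxy-3-methoxyphenyl)(methoxy)methyl]-5,5'-bi(1,3-dioxolane)-4,4'-dione
Product: 10 (2S,3S)-2,3-bis[(4-hydroxy-3-methoxyphenyl)(methoxy)methyl]butane-1,2,3,4-tetraol
Conditions: LiAlH4 (6 equiv), THF, 0 °C; aqueous work-up
Reagents that add atoms: none
Why: Hydride reduction of the two acylal lactones, in which each ring opens to an aldehyde and a hemiacetal that collapses to pivalaldehyde and all carbonyls are reduced; no bond to C8 or C8' is broken, and 0 °C keeps the phenoxide from expelling methoxide.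

Step 6
Reactants: 10 (2S,3S)-2,3-bis[(4-hydroxy-3-methoxyphenyl)(methoxy)methyl]butane-1,2,3,4-tetraol
Product: 11 prinsepiol, (1S,2R,5S,6R)-2,6-bis(4-hydroxy-3-methoxyphenyl)-3,7-dioxabicyclo[3.3.0]octane-1,5-diol
Conditions: CSA (10 mol %), MeCN, 0 °C → rt, stop at full conversion
Reagents that add atoms: none
Why: Acid-catalysed loss of methanol gives the p-hydroxybenzyl cation (protonated p-quinone methide), the electrophile of lignan biosynthesis, and each C9 hydroxyl closes 5-exo onto C7 of the other half (double cycloetherification); allylic 1,3-strain puts the small C8 hydroxyl in the plane of the quinone methide, so the aryl group ends cis to the bridgehead hydroxyl (exo), which sets C7 and C7' as R under kinetic control.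

**Compound list**
1 | (R)-lactic acid (D-lactic acid) | C[C@@H](O)C(=O)O | starting material
2 | pivalaldehyde (2,2-dimethylpropanal) | CC(C)(C)C=O | starting material
3 | (2R,5R)-2-tert-butyl-5-methyl-1,3-dioxolan-4-one (cis) | C[C@H]1O[C@@H](C(C)(C)C)OC1=O | intermediate
4 | (2S,5S)-5-bromo-2-tert-butyl-5-methyl-1,3-dioxolan-4-one (Br trans to tert-butyl; same acetal geometry as 3, descriptor changes by CIP only) | C[C@@]1(Br)O[C@@H](C(C)(C)C)OC1=O | intermediate
5 | (R)-2-tert-butyl-5-methylidene-1,3-dioxolan-4-one | C=C1O[C@@H](C(C)(C)C)OC1=O | intermediate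
6 | 4-iodo-2-methoxyphenol | COc1cc(I)ccc1O | starting material
7 | (2R,5Z)-2-tert-butyl-5-[(4-hydroxy-3-methoxyphenyl)methylidene]-1,3-dioxolan-4-one | COc1cc(/C=C2\O[C@@H](C(C)(C)C)OC2=O)ccc1O | intermediate
8 | (2R,2'R,5S,5'S)-2,2'-di-tert-butyl-5,5'-bis[(3-methoxy-4-oxocyclohexa-2,5-dien-1-ylidene)methyl]-5,5'-bi(1,3-dioxolane)-4,4'-dione (bis-quinone methide) | COC1=CC(=C[C@]2(O[C@@H](C(C)(C)C)OC2=O)[C@]2(C=C3C=CC(=O)C(OC)=C3)O[C@@H](C(C)(C)C)OC2=O)C=CC1=O | intermediate
9 | (2R,2'R,5S,5'S)-2,2'-di-tert-butyl-5,5'-bis[(4-hydroxy-3-methoxyphenyl)(methoxy)methyl]-5,5'-bi(1,3-dioxolane)-4,4'-dione (epimer mixture at the two benzylic carbons) | COc1cc(C(OC)[C@]2(O[C@@H](C(C)(C)C)OC2=O)[C@]2(C(OC)c3ccc(O)c(OC)c3)O[C@@H](C(C)(C)C)OC2=O)ccc1O | intermediate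
10 | (2S,3S)-2,3-bis[(4-hydroxy-3-methoxyphenyl)(methoxy)methyl]butane-1,2,3,4-tetraol (epimer mixture at the two benzylic carbons) | COc1cc(C(OC)[C@@](O)(CO)[C@](O)(CO)C(OC)c2ccc(O)c(OC)c2)ccc1O | intermediate
11 | prinsepiol, (1S,2R,5S,6R)-2,6-bis(4-hydroxy-3-methoxyphenyl)-3,7-dioxabicyclo[3.3.0]octane-1,5-diol | COc1cc([C@H]2OC[C@]3(O)[C@@H](c4ccc(O)c(OC)c4)OC[C@]23O)ccc1O | target

**Step count and risks**

Total steps: 6. Longest linear sequence: 6 (1 → 3 → 5 → 7 → 9 → 10 → 11).

Most likely to fail, first: step 4. The 8–5', 5–5' and 8–O–4' coupling modes compete with 8–8', and the bond between two fully substituted captodative carbons is weak until methanol has added. The fallback sets out from 5 and 6 and comes back at 9. 6 is brominated ortho to the hydroxyl (NBS, MeCN, 0 °C) to 2-bromo-4-iodo-6-methoxyphenol F1. F1 is coupled with 5 under the step 3 conditions, where only the C–I bond reacts, to give the ring-blocked bromo monomer F2. With C5 of the arene blocked, Ag2O in CH2Cl2/MeOH can only give 8–8' or reversible 8–O–4' coupling, and delivers, by way of the dibromo bis-quinone methide F3, the dibromo dimer F4. Hydrodebromination (H2, 10% Pd/C, Et3N, EtOAc, rt; the amine suppresses benzylic C–O hydrogenolysis) returns to 9.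

Second: step 6. Prolonged acid can re-ionise the benzylic ethers and erode the kinetic exo,exo result toward C7 epimers, and a semipinacol shift of the α-hydroxy cation is conceivable. The fallback sets out from 10 and comes back at 11. Ionic hydrogenation (excess Et3SiH, TFA, CH2Cl2, 0 °C) removes both benzylic methoxy groups to give (2R,3R)-2,3-bis[(4-hydroxy-3-methoxyphenyl)methyl]butane-1,2,3,4-tetraol F5. DDQ (2.0 equiv, solid NaHCO3, dioxane, 10 °C; or Ag2O, CH2Cl2) then dehydrogenates each 4-alkyl-2-methoxyphenol to its p-quinone methide without acid. The two C9 hydroxyls close irreversibly under kinetic control, exactly as the biosynthetic bis-quinone methide does, giving 11.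

Third: step 3. Alkene 5 polymerises easily and its acylal is base-sensitive, and the free iodophenol may slow the catalyst. The fallback sets out from 5 and comes back at 7. Br2 (CH2Cl2, −78 °C) adds across the exocyclic alkene to give the dibromide F6. Et3N in the same flask eliminates HBr to give the bromomethylidene dioxolanone F7. Suzuki–Miyaura coupling of F7 with commercial 2-methoxy-4-(4,4,5,5-tetramethyl-1,3,2-dioxaborolan-2-yl)phenol (Pd(PPh3)4, anhydrous CsF, dioxane, 80 °C) gives 7. The alkene geometry is of no consequence for step 4.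

**Further compounds**
F1 | step 4 | 2-bromo-4-iodo-6-methoxyphenol | COc1cc(I)cc(Br)c1O
F2 | step 4 | (2R,5Z)-5-[(3-bromo-4-hydroxy-5-methoxyphenyl)methylidene]-2-tert-butyl-1,3-dioxolan-4-one | COc1cc(/C=C2\O[C@@H](C(C)(C)C)OC2=O)cc(Br)c1O
F3 | step 4 | (2R,2'R,5S,5'S)-5,5'-bis[(3-bromo-5-methoxy-4-oxocyclohexa-2,5-dien-1-ylidene)methyl]-2,2'-di-tert-butyl-5,5'-bi(1,3-dioxolane)-4,4'-dione | COC1=CC(=C[C@]2(O[C@@H](C(C)(C)C)OC2=O)[C@]2(C=C3C=C(Br)C(=O)C(OC)=C3)O[C@@H](C(C)(C)C)OC2=O)C=C(Br)C1=O
F4 | step 4 | (2R,2'R,5S,5'S)-5,5'-bis[(3-bromo-4-hydroxy-5-methoxyphenyl)(methoxy)methyl]-2,2'-di-tert-butyl-5,5'-bi(1,3-dioxolane)-4,4'-dione (benzylic epimer mixture) | COc1cc(C(OC)[C@]2(O[C@@H](C(C)(C)C)OC2=O)[C@]2(C(OC)c3cc(Br)c(O)c(OC)c3)O[C@@H](C(C)(C)C)OC2=O)cc(Br)c1O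
F5 | step 6 | (2R,3R)-2,3-bis[(4-hydroxy-3-methoxyphenyl)methyl]butane-1,2,3,4-tetraol | COc1cc(C[C@@](O)(CO)[C@](O)(CO)Cc2ccc(O)c(OC)c2)ccc1O
F6 | step 3 | (2S)-5-bromo-5-(bromomethyl)-2-tert-butyl-1,3-dioxolan-4-one (C5 epimer mixture; acetal geometry as in 5) | BrCC1(Br)O[C@@H](C(C)(C)C)OC1=O
F7 | step 3 | (2R,5Z)-5-(bromomethylidene)-2-tert-butyl-1,3-dioxolan-4-one | Br/C=C1\O[C@@H](C(C)(C)C)OC1=O
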